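The amount of one portion of partner over the left-handed substrate charged is 0.750. This ratio, partner gone in by the asked time over left-handed substrate charged, is the dosed ratio ρ. Read x, the fraction of left-handed substrate turned into left-handed product, against it.

| setting | north-east | north-west | west | teal | blue | green |
|---|---|---|---|---|---|---|
| left-handed substrate | 16 mM | 16 mM | 16 mM | 16 mM | 16 mM | 16 mM |
| right-handed substrate | 16 mM | 16 mM | 16 mM | 16 mM | 16 mM | 16 mM |
| partner | 24 mM (in portions, 2) | 24 mM (in portions, 2) | 36 mM (in portions, 2) | 24.0 mM (in portions, 2) | 24.0 mM (in portions, 2) | 24.0 mM (in portions, 2) |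
| free catalyst | 11 µM | 24 µM | 16 µM | 16 µM | 16 µM | 16 µM |
| remark | run made earlier; portions every 10 min | run made earlier; portions every 10 min | run made earlier; portions every 10 min | the portions of partner follow each other after 10 min, the first at the start | the portions of partner follow each other after 20 min, the first at the start | the portions of partner follow each other after 40 min, the first at the start |
| time |  |  |  | 20 min | 20 min | 20 min |

| run | time / min | left-handed product / % |
|---|---|---|
| north-east | 2.00 | 8.6 |
| north-east | 4.00 | 15.1 |
| north-east | 10.0 | 24.1 |
| north-east | 25.0 | 44.3 |
| north-west | 3.00 | 20.0 |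
| north-west | 8.00 | 29.4 |
| north-west | 15.0 | 45.1 |
| north-west | 25.0 | 48.7 |
| west | 3.00 | 22.2 |
| west | 8.00 | 34.6 |
| west | 15.0 | 47.4 |
| west | 25.0 | 49.9 |

(each reading ± 0.5 percentage points)

- free catalyst is single-handed; left-handed substrate and right-handed substrate are mirror images of each other, charged as a racemate, each of them at the stated concentration
- percentages count the whole charge, also what has not yet gone in
- a step back or a flat step of under half a percent of the largest counts as no turn
- "hardly changes" means that all values lie within two and a half points (for a concentration: within two and a half percent of the largest)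

- [left-handed product] at the end for teal, blue, green, in this order
- how the row runs (rises all the way / falls, then rises / falls all the way / hardly changes / rises, then falls)

1. Main step alone. I take left-handed substrate and partner to react one for one, so x is capped by the lower of ρ and 1. Green's second portion comes later than the end, and I count blue's, due at 20 min, as falling just after the end. So ρ stays 0.750 in blue and green, and partner is their limiting reagent. Teal has both portions in, so its ρ is 1.50, and left-handed substrate caps it.

2. Add the rate. I assume dx/dt = κ(1 − x)(ρ − x), which integrates for one portion to x = ρ(E − 1)/(E − ρ), with E = exp(κ(1 − ρ)t). The west run has the same 16 µM of free catalyst and a first portion of ρ = 1.12. Its reading at 8.00 min gives x = 0.692, so κ reads 0.223 min⁻¹. By 20 min, blue and green reach x = 0.668, which lies under the cap.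

3. Add teal's second portion. The first leg gives x = 0.562 at 10 min. I put that answer back in as the new start, with ρ now 1.50, and go round once more. The second leg ends at x = 0.909, more than with one portion.

4. The rest. West's last reading, 49.9%, stands at the left-handed half of the charge, 50.0%, so I count no left-handed product from right-handed substrate.

My row is 14.6 mM, 10.7 mM, 10.7 mM: it falls, then stays flat, which counts as falling all the way.

The forecast differs from this, giving 15.55 mM, 15.6 mM, 15.65 mM, hardly changes, on the words “I read "20 min" as the hold after the last portion”.

The flask gives 14.6 mM, 10.6 mM, 10.6 mM: falls all the way.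

    free catalyst + left-handed substrate ⇌ catalyst intermediate A (K = 27.0 L mol⁻¹, k = 5.60 × 10⁵ L mol⁻¹ min⁻¹)
    free catalyst + right-handed substrate ⇌ catalyst intermediate B (K = 37.0 L mol⁻¹, k = 16000 L mol⁻¹ s⁻¹)
    partner + catalyst intermediate A → free catalyst + left-handed product (k = 94000 L mol⁻¹ min⁻¹)
    partner + catalyst intermediate B → free catalyst + right-handed product (k = 1500 L mol⁻¹ min⁻¹)
    free catalyst ⇌ dormant form (K = 0.860, k = 4.50 min⁻¹)

Blue ends at x = 0.662, under its ρ of 0.750, with partner in the flask at 4.2% of its whole charge. Green, with the same ρ, ends at the same 10.6 mM, while teal, at ρ = 1.50, ends at x = 0.912. At 5.82 min in teal, catalyst intermediate A falls back 49 times faster than it goes on. At 10.0 min in teal it holds 7.08% of the catalyst, less than the 22.1% in catalyst intermediate B.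

Readings and results are calculated on assumed constants, and the scatter is random.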